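**The vessel.** Our vessel is stirred and isothermal, and it holds a racemate of substrates with a single-handed catalyst while partner is fed in. We count everything as a fraction of the charge, so the added feed volume drops out of our reckoning.

| flask | left-handed substrate | right-handed substrate | partner | catalyst | remark | time |
|---|---|---|---|---|---|---|
| dawn | 10 mM | 10 mM | 20 mM (fed, over 10 s) | 0.24 mM | run made earlier; the fed solution adds 0.10 times the starting volume |  |
| winter | 40 mM | 40 mM | 20 mM (fed, over 10 s) | 0.24 mM | run made earlier; the fed solution adds 0.10 times the starting volume |  |
| summer | 20 mM | 20 mM | 20 mM (fed, over 10 s) | 0.48 mM | run made earlier; the fed solution adds 0.10 times the starting volume |  |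
| flask | 20 mM | 20 mM | 20.0 mM (fed, over 10 s) | 0.24 mM | the fed solution adds 0.10 times the starting volume | 4.0 h |

| run | time / h | left-handed substrate / % | left-handed product / % |
|---|---|---|---|
| dawn | 0.333 | 0 | 49.7 |
| dawn | 0.667 | 0.3 | 51.2 |
| dawn | 1.00 | 0 | 50.4 |
| dawn | 2.00 | 0 | 49.7 |
| dawn | 4.00 | 0 | 50.3 |
| winter | 0.833 | 34.7 | 12.2 |
| winter | 1.50 | 35.5 | 13.5 |
| winter | 2.50 | 35.0 | 12.8 |
| winter | 3.00 | 34.4 | 11.8 |
| winter | 4.00 | 36.2 | 13.7 |
| summer | 0.333 | 21.1 | 25.1 |
| summer | 0.667 | 21.5 | 25.5 |
| summer | 1.00 | 21.0 | 24.9 |
| summer | 2.00 | 21.2 | 25.0 |
| summer | 4.00 | 21.1 | 25.5 |

(scatter of a reading: 0.5 percentage points)

- catalyst is single-handed; left-handed substrate and right-handed substrate are mirror images of each other, charged as a racemate, each of them at the stated concentration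
- every charge counts on the volume at the start, and the solution that is fed holds the whole dose
- the analysis behind the earlier runs scatters by 0.5 percentage points, standard deviation
- the reaction counts as stopped when no species that holds the left-handed substrate and right-handed substrate together changes by six tenths of a point or more over the second half of the time

- the state of affairs at 4.0 h: stopped, and by what, or still going (all of the left-handed substrate has reacted / no working catalyst is left / it is still moving / the partner has run out first / forward and back rates have come level)
- how much of the left-handed substrate and right-handed substrate together has reacted by 4.0 h
- how much left-handed product there is at 4.0 h, in percent of the left-handed substrate and right-handed substrate together charged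
- how much right-handed substrate there is at 4.0 h, in percent of the left-handed substrate and right-handed substrate together charged
- how much right-handed product there is at 4.0 h, in percent of the left-handed substrate and right-handed substrate together charged

**First seconds.** Partner enters the flask over 10 s. The dawn run, with the same catalyst charge of 0.24 mM, already reads 0% left-handed substrate at 0.333 h, which is earlier than the asked time. We therefore expect the flask to be at rest long before 4.0 h.

**The middle.** Both substrates meet the same partner and catalyst. If each is consumed in proportion to itself, dividing the two rates cancels partner, catalyst and time. Integrating then leaves one constant, the selectivity factor: the logarithm of the surviving fraction of left-handed substrate's own charge over the same logarithm for right-handed substrate.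

The summer run has a ceiling of 50.0% reacted and a mean left-handed substrate reading of 21.2%. The balance gives the unread right-handed substrate, and so a factor of 1.56, meaning that in the summer readings left-handed substrate goes faster than right-handed substrate. The winter means give 1.55 from different charges.

**The end.** The flask holds less partner than the two substrates together, so, at one partner for each substrate, partner is the limiting reagent and we expect 50.0% reacted. The flask has the summer charges apart from catalyst, so we reckon 21.2% left-handed substrate and 28.8% right-handed substrate.

At 4.00 h, left-handed product reads 50.3%, 13.7% and 25.5% in dawn, winter and summer. The summer reading is half of the summer ceiling, and it is less than the left-handed substrate consumed in the summer run. We read this as the products evening out, and so expect 25.0% of each.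

**The forecast.** It says the partner has run out first, with 50% reacted, 25.2% left-handed product, 29% right-handed substrate and 20% right-handed product, which differs from our reckoning on that last figure. Its ground is that “Doubling the catalyst in summer only changes the speed”.

**The flask.** The flask gives: the partner has run out first, with 50.0% reacted, 25.0% left-handed product, 29.0% right-handed substrate and 25.0% right-handed product, against the forecast's 20%. Partner stands at 0% at 4.00 h.

    left-handed product ⇌ right-handed product (k = 0.00191 /s)
    partner + catalyst + left-handed substrate → catalyst + left-handed product (k = 1.02 × 10⁵ /M²/s)
    partner + catalyst + right-handed substrate → catalyst + right-handed product (k = 64200 /M²/s)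

**More partner.** In the flask, left-handed substrate keeps 42% of its own charge. The factor 1.56 turns that into 57.3% of right-handed substrate's own charge, and the flask holds 58%. A neighbouring flask with 34 mM of partner has a ceiling of 85.0% and reacts 85.0%. Its left-handed substrate keeps 8.6% of its own charge, from which the factor gives 20.7% for right-handed substrate, and that neighbouring flask holds 21%.

The numbers in the tables are simulated for substances that don't exist, noise included.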